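Everything rests on cutting the C1–C2 bond of ring A. The carbinol carbon C1 and the bromine-bearing C3 are separated only by the C2 methylene group. Such a γ-bromo alcohol is what a ketone delivers when an alkene adds to it and bromide quenches the cation (halo-Prins reaction). In the last step titanium(IV) bromide lets the terminal alkene carbon attack the acetyl carbonyl. This closes ring A onto the spiro carbon C6, forms C3–Br and sets C1 and C3 under Lewis-acidic conditions, away from the basic media in which the product would fragment (Grob). The precursor is monocyclic: a cyclohexene whose (S)-configured quaternary C6 carries acetyl and 2-methylpent-4-en-2-yl groups and whose C9 bears the (E)-bromomethylidene unit.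

Key step: step 5

Remarks on the chemistry
- Atom numbers follow the spiro[5.5]undecane name of the target and are kept for all intermediates. C1 is the carbinol carbon, C2 is CH2, C3 is CHBr, C4 is CH2, C5 is CMe2 and C6 is the spiro centre. Ring B holds C7=C8, C9 with the exocyclic C12, C10 and C11.
- The target SMILES reads as (1S,3R,6S,9E). In the ring A chair, OH is axial, the C1 methyl is equatorial and Br is equatorial, so OH and Br are 1,3-trans. C7 is axial and anti to oxygen, and C11 is equatorial. Br on C12 is cis to C10. C6 has the same spatial arrangement in 10, 12 and 14.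
- Relative to its ketone, the alkene of the precursor is δ,ε (C3=C2). This is what a six-membered ring containing both alkene carbons requires.
- Assumption: the sense of induction of the chiral acid in step 3 cannot be predicted for this dienophile. The BINOL antipode that gives (S)-10 is used, and preparation of the catalyst is not counted.

Step 1
Reactants: 1 mesityl oxide (4-methylpent-3-en-2-one); 2 allyltrimethylsilane; 3 N,N-dimethylmethyleneiminium iodide
Product: 5 3-[(dimethylamino)methyl]-4,4-dimethylhept-6-en-2-one (racemic), via titanium enolate 4 (not isolated)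
Conditions: TiCl4 (1.05 equiv), CH2Cl2, −78 °C; then 3, −78 °C → rt; aq K2CO3
Reagents that add atoms: none
Why: Hosomi–Sakurai conjugate allylation creates the quaternary C5 on the β,β-disubstituted enone, and the regiodefined enolate 4 is caught at C6 by the small iminium ion (Mannich reaction), a position that enolisation of the free ketone would not address, the new stereocentre being racemic and erased in step 2.

Step 2
Reactants: 5 3-[(dimethylamino)methyl]-4,4-dimethylhept-6-en-2-one
Product: 7 4,4-dimethyl-3-methylidenehept-6-en-2-one, via ammonium iodide 6 (not isolated)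
Conditions: MeI, MeCN, rt; then K2CO3, CH2Cl2/H2O, rt
Reagents that add atoms: none
Why: Quaternisation turns the amine into a leaving group and carbonate induces E1cB (Hofmann-type) loss of trimethylamine, the usual second half of a Mannich methylenation, under conditions that leave the isolated alkene untouched.

Step 3
Reactants: 7 4,4-dimethyl-3-methylidenehept-6-en-2-one; 8 (E)-1-methoxy-3-(trimethylsilyloxy)buta-1,3-diene
Product: 10 (4S)-4-acetyl-4-(2-methylpent-4-en-2-yl)cyclohex-2-en-1-one, via silyl enol ether cycloadduct 9 (not isolated)
Conditions: confined BINOL-derived imidodiphosphorimidate (IDPi) acid (3 mol %), toluene, −40 °C; then 1 M HCl, THF, 0 °C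
Reagents that add atoms: none
Why: Catalytic asymmetric Diels–Alder reaction of an α-methylene ketone: the confined chiral acid, silylated in situ by 8 to a chiral silylium Lewis acid, activates the carbonyl group and shields one face of C6=C11, the nucleophilic CH2 end of 8 bonds to C11 and the methoxy-bearing end to C6, so that C6 is set by the catalyst whichever C7 epimer of 9 forms, and acid then removes silicon and methanol, which fixes the enone on the C7 side irreversibly.

Step 4
Reactants: 10 (4S)-4-acetyl-4-(2-methylpent-4-en-2-yl)cyclohex-2-en-1-one; 11 (bromomethyl)triphenylphosphonium bromide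
Product: 12 1-[(1S,4E)-4-(bromomethylidene)-1-(2-methylpent-4-en-2-yl)cyclohex-2-en-1-yl]ethan-1-one
Conditions: NaHMDS (slightly less than 11), THF, −78 °C; then 10, −78 → 0 °C
Reagents that add atoms: none
Why: Wittig olefination: the non-stabilised ylide adds 1,2 to the open enone carbonyl only, the acetyl group being buried between the quaternary C5 and C6, bromine is expected to favour the C10 side (E) because the in-plane C8–H causes more allylic strain than the staggered C10 hydrogens, the minor Z isomer is removed by chromatography, and the amide base avoids the nucleophilic deacetylation (vinylogous retro-Claisen) that alkoxides could cause.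

Step 5
Reactants: 12 1-[(1S,4E)-4-(bromomethylidene)-1-(2-methylpent-4-en-2-yl)cyclohex-2-en-1-yl]ethan-1-one
Product: 14 (1S,3R,6S,9E)-3-bromo-9-(bromomethylidene)-1,5,5-trimethylspiro[5.5]undec-7-en-1-ol (target), via tribromotitanium alkoxide 13 (not isolated)
Conditions: TiBr4 (2 equiv), n-Bu4NBr (0.5 equiv, bromide shuttle), 2,6-di-tert-butyl-4-methylpyridine (0.5 equiv), CH2Cl2 (0.01 M), −78 → −40 °C; cold pH 7 phosphate buffer; neutral silica
Reagents that add atoms: titanium tetrabromide, Br[Ti](Br)(Br)Br
Why: TiBr4 binds the acetyl oxygen, the only Lewis-basic site, the terminal alkene carbon C2 adds to C1 and bromide closes the charge that builds up at C3, so that C1–C2, ring A and C3–Br arise together in what is the microscopic reverse of the Grob fragmentation of the product. The closest known reaction type is the titanium(IV) halide Prins cyclisation of δ,ε-unsaturated methyl ketones to 3-halo-1-methylcyclohexanols; bromide in place of chloride, the doubly neopentyl ketone and the neighbouring bromodiene are the extensions. Ring A closes 6-endo at the alkene (exo at C=O) through a chair, because bonding through C3 would give a five-membered ring and a primary C2 cation, and the quaternary C5 and C6 press the chain ends together (Thorpe–Ingold effect). C1 is controlled by C6: the acetyl methyl takes the equatorial site to stay clear of the axial C5 methyl, O–Ti becomes axial, and the flat sp2 arm C7 rather than C11H2 should occupy the axial site beside the incoming C2, which places oxygen anti to C7 as in the target; this C7/C11 choice is the weakest point. C3 is controlled by anti addition: simpler substrates are known to receive the halide internally from titanium on the axial, oxygen-syn side, so an external bromotitanate (TiBr4 plus catalytic n-Bu4NBr, regenerated) is offered, which can enter only antiperiplanar to the forming C1–C2 bond, i.e. equatorially and trans to oxygen, the axial lobe being screened by O–Ti and the axial C5 methyl. Chemoselectivity is needed against the bromodiene and is secured by its electron-poor character, by its inability to reach C1, by low temperature and high dilution, and by the hindered pyridine, which removes HBr before it can add to an alkene, scramble C9=C12 or ionise the tertiary C1–O bond.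

Compound list
1 | mesityl oxide | CC(C)=CC(C)=O | starting material
2 | allyltrimethylsilane | C=CC[Si](C)(C)C | starting material
3 | N,N-dimethylmethyleneiminium iodide | C[N+](C)=C.[I-] | starting material
4 | trichlorotitanium (Z)-enolate of 4,4-dimethylhept-6-en-2-one | C=CCC(C)(C)/C=C(/C)O[Ti](Cl)(Cl)Cl | intermediate
5 | 3-[(dimethylamino)methyl]-4,4-dimethylhept-6-en-2-one (racemic) | C=CCC(C)(C)C(CN(C)C)C(C)=O | intermediate
6 | 2-acetyl-N,N,N,3,3-pentamethylhex-5-en-1-aminium iodide (racemic) | C=CCC(C)(C)C(C[N+](C)(C)C)C(C)=O.[I-] | intermediate
7 | 4,4-dimethyl-3-methylidenehept-6-en-2-one | C=CCC(C)(C)C(=C)C(C)=O | intermediate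
8 | (E)-1-methoxy-3-(trimethylsilyloxy)buta-1,3-diene | CO/C=C/C(=C)O[Si](C)(C)C | starting material
9 | 1-[(1R)-2-methoxy-1-(2-methylpent-4-en-2-yl)-4-(trimethylsilyloxy)cyclohex-3-en-1-yl]ethan-1-one (methoxy carbon C7 uncontrolled, erased in the same flask) | C=CCC(C)(C)[C@@]1(C(C)=O)C(OC)C=C(O[Si](C)(C)C)CC1 | intermediate
10 | (4S)-4-acetyl-4-(2-methylpent-4-en-2-yl)cyclohex-2-en-1-one | C=CCC(C)(C)[C@@]1(C(C)=O)C=CC(=O)CC1 | intermediate
11 | (bromomethyl)triphenylphosphonium bromide | BrC[P+](c1ccccc1)(c1ccccc1)c1ccccc1.[Br-] | starting material
12 | 1-[(1S,4E)-4-(bromomethylidene)-1-(2-methylpent-4-en-2-yl)cyclohex-2-en-1-yl]ethan-1-one | C=CCC(C)(C)[C@@]1(C(C)=O)C=C/C(=C/Br)CC1 | intermediate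
13 | tribromotitanium alkoxide of 14 | CC1(C)C[C@@H](Br)C[C@](C)(O[Ti](Br)(Br)Br)[C@@]12C=C/C(=C/Br)CC2 | intermediate
14 | (1S,3R,6S,9E)-3-bromo-9-(bromomethylidene)-1,5,5-trimethylspiro[5.5]undec-7-en-1-ol | CC1(C)C[C@@H](Br)C[C@](C)(O)[C@@]12C=C/C(=C/Br)CC2 | target

Total step count: 5. Longest linear sequence: 5 (1 → 5 → 7 → 10 → 12 → 14).

Steps most likely to fail

Risk 1, step 5.
- What may go wrong: the two chairs that differ in which ring B arm is axial may be used alike, which would mean poor facial selectivity at C1. Bromide may be handed over internally from titanium to the axial lobe of C3. The secondary cation may also escape by hydride shift, proton loss or transannular attack of C7=C8.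
- Fallback: starting again from 12, one-pass stereocontrol is given up in favour of a correct-and-recycle scheme built on two known reactions, and the bromohydrins are separated on neutral silica.
- The C3 epimer with axial bromide is (1S,3S,6S,9E)-3-bromo-9-(bromomethylidene)-1,5,5-trimethylspiro[5.5]undec-7-en-1-ol F1. It is warmed with LiBr in acetone, and Finkelstein-type SN2 exchange inverts C3 and relieves the syn-axial Br/CH3/OH strain. The exchange cannot run backwards, because the rear side of the equatorial bromide is closed by the axial OH and the axial C5 methyl. This rejoins the route at 14.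
- The wrong-chair isomer is (1R,3S,6S,9E)-3-bromo-9-(bromomethylidene)-1,5,5-trimethylspiro[5.5]undec-7-en-1-ol F2. Its equatorial bromide is antiperiplanar to C1–C2. KOt-Bu in THF at 0 °C cleaves it by Grob fragmentation back to 12 with C6 untouched, and the material is resubmitted to step 5.

Risk 2, step 3.
- What may go wrong: the hindered dienophile may react too slowly. A stepwise Mukaiyama–Michael course may erode facial control. The diene may be lost by protodesilylation.
- Fallback: starting from 7 and 8, asymmetric catalysis is replaced by resolution.
- Uncatalysed cycloaddition in toluene at 110 °C should give the racemic cycloadduct 1-[2-methoxy-1-(2-methylpent-4-en-2-yl)-4-(trimethylsilyloxy)cyclohex-3-en-1-yl]ethan-1-one F3.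
- The same acid treatment gives racemic 4-acetyl-4-(2-methylpent-4-en-2-yl)cyclohex-2-en-1-one F4.
- F4 is separated by preparative supercritical-fluid chromatography on a polysaccharide chiral phase. The (S)-enantiomer is 10 and rejoins the route there. The (4R)-4-acetyl-4-(2-methylpent-4-en-2-yl)cyclohex-2-en-1-one F5 is set aside.

Risk 3, step 4.
- What may go wrong: E/Z discrimination may be poor, because the C8 and C10 flanks of the carbonyl group differ little in size. Halogen scrambling of the ylide is a further risk.
- Fallback: starting from 10, the C8 flank is enlarged temporarily.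
- Iodine/pyridine α-iodination of the enone gives (4S)-4-acetyl-2-iodo-4-(2-methylpent-4-en-2-yl)cyclohex-2-en-1-one F6.
- The same Wittig reagent must now place bromine away from the large in-plane iodine. This gives 1-[(1S,4E)-4-(bromomethylidene)-3-iodo-1-(2-methylpent-4-en-2-yl)cyclohex-2-en-1-yl]ethan-1-one F7.
- Pd(PPh3)4 with Bu3SnH in THF at rt removes only iodine, since oxidative addition into C–I is faster than into C–Br. This rejoins the route at 12.

Further compounds
F1 | step 5 | (1S,3S,6S,9E)-3-bromo-9-(bromomethylidene)-1,5,5-trimethylspiro[5.5]undec-7-en-1-ol | CC1(C)C[C@H](Br)C[C@](C)(O)[C@@]12C=C/C(=C/Br)CC2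
F2 | step 5 | (1R,3S,6S,9E)-3-bromo-9-(bromomethylidene)-1,5,5-trimethylspiro[5.5]undec-7-en-1-ol | CC1(C)C[C@H](Br)C[C@@](C)(O)[C@@]12C=C/C(=C/Br)CC2
F3 | step 3 | racemic 1-[2-methoxy-1-(2-methylpent-4-en-2-yl)-4-(trimethylsilyloxy)cyclohex-3-en-1-yl]ethan-1-one | C=CCC(C)(C)C1(C(C)=O)C(OC)C=C(O[Si](C)(C)C)CC1
F4 | step 3 | racemic 4-acetyl-4-(2-methylpent-4-en-2-yl)cyclohex-2-en-1-one | C=CCC(C)(C)C1(C(C)=O)C=CC(=O)CC1
F5 | step 3 | (4R)-4-acetyl-4-(2-methylpent-4-en-2-yl)cyclohex-2-en-1-one | C=CCC(C)(C)[C@]1(C(C)=O)C=CC(=O)CC1
F6 | step 4 | (4S)-4-acetyl-2-iodo-4-(2-methylpent-4-en-2-yl)cyclohex-2-en-1-one | C=CCC(C)(C)[C@@]1(C(C)=O)C=C(I)C(=O)CC1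
F7 | step 4 | 1-[(1S,4E)-4-(bromomethylidene)-3-iodo-1-(2-methylpent-4-en-2-yl)cyclohex-2-en-1-yl]ethan-1-one | C=CCC(C)(C)[C@@]1(C(C)=O)C=C(I)/C(=C/Br)CC1
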